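Numbering used below: ring C1 carries the side chain, C2 OH, C3 OMe, C4 Me, C5 OH, C6 H; C7 is the alkene carbon on C1 and C8 the ester-bearing stereocentre (S).
Retrosynthesis: cut the C8–O acyl bond (angelate), return C2/C5 to a para-dimethoxy pair, cut C1–C7 and C2–O together, and in the chain cut C7–C8 (ynone stage) after trading C7–Br for an alkyne C–H.
Enabling feature: C1 and C2 are adjacent ring atoms and C2 lies next to the C3 methoxy group, so a C1≡C2 aryne is polarised to take carbon at C1 and lithium (then oxygen) at C2; its precursor is a symmetrical chloroarene with two identical C–H sites.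
Forward: C7–C8 is made by acetylide addition to a Weinreb amide, the chain is reduced and bromoborated, its dianion is joined to the aryne (C1–C7, then C2–O), the phenol is methylated, C8–OH is angeloylated, and oxidation then reduction unveils the hydroquinone; no ring is formed at any stage.
Stereochemistry: C8 is set by Noyori transfer hydrogenation of the ynone with the (S,S)-catalyst and is not touched afterwards (later steps act at oxygen or elsewhere); the Z alkene of the ester comes from angelic acid.

Key step: step 8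

Step 1
Reactants: 1 2,6-dimethoxytoluene
Product: 2 2-(3,5-dimethoxy-4-methylphenyl)-4,4,5,5-tetramethyl-1,3,2-dioxaborolane
Conditions: B2pin2 (1.0 equiv), [Ir(OMe)(cod)]2 (1.5 mol %), 4,4'-di-tert-butyl-2,2'-bipyridine (3 mol %), THF, 80 °C
Reagents that add atoms: bis(pinacolato)diboron, CC1(C)OB(OC1(C)C)B1OC(C)(C)C(C)(C)O1
Why: Iridium-catalysed C–H borylation is sterically controlled and should select the only ring C–H without an ortho substituent, the one para to the methyl group.

Step 2
Reactants: 2 2-(3,5-dimethoxy-4-methylphenyl)-4,4,5,5-tetramethyl-1,3,2-dioxaborolane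
Product: 3 5-chloro-1,3-dimethoxy-2-methylbenzene
Conditions: CuCl2 (3 equiv), MeOH/H2O (1:1), 80 °C
Reagents that add atoms: copper dichloride (CuCl2), Cl[Cu]Cl
Why: Copper-mediated ipso chlorodeboronation of an aryl pinacol boronate replaces boron by chlorine at the same carbon and so delivers the symmetrical aryne precursor.

Step 3
Reactants: 4 4-methylpent-3-enoic acid
Product: 6 N-methoxy-N,4-dimethylpent-3-enamide, via acyl imidazole 5 (not isolated)
Conditions: 1,1'-carbonyldiimidazole, CH2Cl2, 0 °C to rt; then MeNH(OMe)·HCl, rt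
Reagents that add atoms: N,O-dimethylhydroxylamine hydrochloride, CNOC.Cl
Why: Weinreb amide formation through the acyl imidazolide runs near neutrality, so the β,γ-alkene should not move into conjugation.

Step 4
Reactants: 6 N-methoxy-N,4-dimethylpent-3-enamide; 7 ethynyltrimethylsilane
Product: 10 6-methyl-1-(trimethylsilyl)hept-5-en-1-yn-3-one, via lithium (trimethylsilyl)acetylide 8 (not isolated), via lithium hemiaminal chelate 9 (not isolated)
Conditions: 7, n-BuLi, THF, −78 °C; then 6, −78 to 0 °C; AcOH, −78 °C
Reagents that add atoms: none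
Why: In this Weinreb ketone synthesis the acetylide adds once and stops at the chelated tetrahedral adduct, and the cold acidic quench releases the ynone without base-induced isomerisation of the skipped enone.

Step 5
Reactants: 10 6-methyl-1-(trimethylsilyl)hept-5-en-1-yn-3-one
Product: 11 (3S)-6-methyl-1-(trimethylsilyl)hept-5-en-1-yn-3-ol
Conditions: Ru[(S,S)-TsNCHPhCHPhNH](p-cymene) (1 mol %), i-PrOH, rt
Reagents that add atoms: none
Why: Noyori asymmetric transfer hydrogenation of an α,β-acetylenic ketone under base-free conditions delivers hydride to one carbonyl face, the alkyne taking the place of the aryl group in the six-membered transition state, so the (S,S)-catalyst should give the S alcohol at C8.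

Step 6
Reactants: 11 (3S)-6-methyl-1-(trimethylsilyl)hept-5-en-1-yn-3-ol
Product: 12 (3S)-6-methylhept-5-en-1-yn-3-ol
Conditions: K2CO3, MeOH, rt
Reagents that add atoms: none
Why: Methanolysis of the alkynyl C–Si bond is a standard protodesilylation that leaves the carbinol centre and the alkene untouched.

Step 7
Reactants: 12 (3S)-6-methylhept-5-en-1-yn-3-ol
Product: 14 (3S)-2-bromo-6-methylhepta-1,5-dien-3-ol, via bis-borylated bromoalkene 13 (not isolated)
Conditions: B-bromo-9-BBN (2.2 equiv), 2,6-di-tert-butylpyridine (1.2 equiv), CH2Cl2, 0 °C; AcOH, 0 °C to rt; aq NaHCO3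
Reagents that add atoms: B-bromo-9-borabicyclo[3.3.1]nonane, BrB1C2CCCC1CCC2
Why: In this haloboration–protonolysis the first equivalent of bromoborane masks the hydroxyl as a borinate while the hindered base takes up the hydrogen bromide, the second adds syn and Markovnikov across the terminal alkyne only, and acetic acid cleaves the alkenyl C–B bond to leave the 2-bromo-1-alkene with C8 unchanged.

Step 8
Reactants: 3 5-chloro-1,3-dimethoxy-2-methylbenzene; 14 (3S)-2-bromo-6-methylhepta-1,5-dien-3-ol
Product: 20 6-[(3S)-3-hydroxy-6-methylhepta-1,5-dien-2-yl]-2,4-dimethoxy-3-methylphenol, via alkoxide vinyllithium 15 (not isolated), via ortho-lithiated aryl chloride 16 (not isolated), via 3-methoxyaryne 17 (not isolated), via aryllithium adduct 18 (not isolated), via aryl dimethyl boronate 19 (not isolated)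
Conditions: 14, t-BuLi (3.0 equiv), Et2O, −78 °C; 3 (1.1 equiv), s-BuLi (1.1 equiv), THF, −78 °C, then added slowly to 15 at −30 °C; B(OMe)3, −78 °C to rt; H2O2, aq NaOH, 0 °C
Reagents that add atoms: hydrogen peroxide, OO
Why: sec-Butyllithium removes one of the two equivalent protons between chlorine and methoxy, and on warming the aryllithium 16 loses lithium chloride to give aryne 17, whose C1≡C2 bond is distorted and polarised by the adjacent C3 methoxy group. The alkenyl carbon of 15 adds at C1, the aryne carbon remote from the methoxy group, because the carbanion developing at C2 is stabilised inductively and by O–Li chelation; this forms C1–C7 and leaves aryllithium 18, which trimethyl borate captures and alkaline peroxide converts into the C2–O bond by aryl migration from boron to oxygen. The closest known reaction type is carbolithiation of a 3-alkoxybenzyne by an organolithium followed by electrophilic trapping of the resulting 2-lithioanisole. No ring closes and no stereocentre is created; C8 is carried through as its lithium alkoxide, which also avoids the silyl migration or elimination that an O-protected reagent would risk. The step needs regioselective addition, secured by the C3 methoxy group and by the symmetry of 3 that makes both lithiation sites identical, and chemoselective capture of the aryne by 15 over 16, secured by feeding 16 slowly into 15 with no amine and no excess alkyllithium present.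

Step 9
Reactants: 20 6-[(3S)-3-hydroxy-6-methylhepta-1,5-dien-2-yl]-2,4-dimethoxy-3-methylphenol
Product: 21 (3S)-6-methyl-2-(2,3,5-trimethoxy-4-methylphenyl)hepta-1,5-dien-3-ol
Conditions: Me2SO4, K2CO3, acetone, 40 °C
Reagents that add atoms: dimethyl sulfate, COS(=O)(=O)OC
Why: Carbonate deprotonates only the phenol, so this Williamson methylation caps C2–OH selectively, leaves the secondary alcohol free and turns C2/C5 into a para-dimethoxy pair.

Step 10
Reactants: 21 (3S)-6-methyl-2-(2,3,5-trimethoxy-4-methylphenyl)hepta-1,5-dien-3-ol; 22 angelic acid [(2Z)-2-methylbut-2-enoic acid]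
Product: 24 (3S)-6-methyl-2-(2,3,5-trimethoxy-4-methylphenyl)hepta-1,5-dien-3-yl (2Z)-2-methylbut-2-enoate, via mixed anhydride 23 (not isolated)
Conditions: 22, 2,4,6-trichlorobenzoyl chloride, Et3N, toluene, rt; then 21, 80 °C
Reagents that add atoms: none
Why: Yamaguchi-type esterification through the hindered mixed anhydride, run without a nucleophilic pyridine catalyst, acylates the alcohol at the angeloyl carbonyl with retention at C8 and avoids the addition–elimination pathway that turns angelates into tiglates.

Step 11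
Reactants: 24 (3S)-6-methyl-2-(2,3,5-trimethoxy-4-methylphenyl)hepta-1,5-dien-3-yl (2Z)-2-methylbut-2-enoate
Product: 25 (3S)-2-(5-methoxy-4-methyl-3,6-dioxocyclohexa-1,4-dien-1-yl)-6-methylhepta-1,5-dien-3-yl (2Z)-2-methylbut-2-enoate
Conditions: (NH4)2Ce(NO3)6 (2.5 equiv), MeCN/H2O (2:1), 0 °C
Reagents that add atoms: water, O
Why: Oxidative demethylation of a 1,4-dimethoxyarene by tetravalent cerium runs through the arene radical cation and ipso attack of water, and the para pair C2/C5 should be lost in preference to the ortho pair, so the C3 methoxy group stays on the quinone.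

Step 12
Reactants: 25 (3S)-2-(5-methoxy-4-methyl-3,6-dioxocyclohexa-1,4-dien-1-yl)-6-methylhepta-1,5-dien-3-yl (2Z)-2-methylbut-2-enoate
Product: 26 (3S)-2-(2,5-dihydroxy-3-methoxy-4-methylphenyl)-6-methylhepta-1,5-dien-3-yl (2Z)-2-methylbut-2-enoate
Conditions: Na2S2O4, EtOAc/H2O, rt, under argon
Reagents that add atoms: none
Why: Dithionite reduction of the quinone to the hydroquinone is a near-neutral two-electron, two-proton transfer that should leave the angelate, the allylic ester and C8 untouched.

Compound list
1 | 2,6-dimethoxytoluene | Cc1c(OC)cccc1OC | starting material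
2 | 2-(3,5-dimethoxy-4-methylphenyl)-4,4,5,5-tetramethyl-1,3,2-dioxaborolane | COc1cc(cc(OC)c1C)B1OC(C)(C)C(C)(C)O1 | intermediate
3 | 5-chloro-1,3-dimethoxy-2-methylbenzene | COc1cc(Cl)cc(OC)c1C | intermediate
4 | 4-methylpent-3-enoic acid | CC(C)=CCC(=O)O | starting material
5 | 1-(1H-imidazol-1-yl)-4-methylpent-3-en-1-one | CC(C)=CCC(=O)n1ccnc1 | intermediate
6 | N-methoxy-N,4-dimethylpent-3-enamide | CC(C)=CCC(=O)N(C)OC | intermediate
7 | ethynyltrimethylsilane | C#C[Si](C)(C)C | starting material
8 | lithium (trimethylsilyl)acetylide | [Li]C#C[Si](C)(C)C | intermediate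
9 | lithium 3-[methoxy(methyl)amino]-6-methyl-1-(trimethylsilyl)hept-5-en-1-yn-3-olate | CC(C)=CCC(O[Li])(C#C[Si](C)(C)C)N(C)OC | intermediate
10 | 6-methyl-1-(trimethylsilyl)hept-5-en-1-yn-3-one | CC(C)=CCC(=O)C#C[Si](C)(C)C | intermediate
11 | (3S)-6-methyl-1-(trimethylsilyl)hept-5-en-1-yn-3-ol | C[Si](C)(C)C#C[C@H](CC=C(C)C)O | intermediate
12 | (3S)-6-methylhept-5-en-1-yn-3-ol | C#C[C@H](CC=C(C)C)O | intermediate
13 | 9-{(1Z,3S)-2-bromo-3-[(9-borabicyclo[3.3.1]nonan-9-yl)oxy]-6-methylhepta-1,5-dien-1-yl}-9-borabicyclo[3.3.1]nonane | Br/C(=C\B1C2CCCC1CCC2)[C@H](CC=C(C)C)OB1C2CCCC1CCC2 | intermediate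
14 | (3S)-2-bromo-6-methylhepta-1,5-dien-3-ol | C=C(Br)[C@H](CC=C(C)C)O | intermediate
15 | lithium (3S)-2-lithio-6-methylhepta-1,5-dien-3-olate | [Li]C(=C)[C@H](CC=C(C)C)O[Li] | intermediate
16 | (6-chloro-2,4-dimethoxy-3-methylphenyl)lithium | COc1cc(Cl)c([Li])c(OC)c1C | intermediate
17 | 1,2-didehydro-3,5-dimethoxy-4-methylbenzene | COC1=C(C)C(OC)=CC#C1 | intermediate
18 | lithium (3S)-2-(2-lithio-3,5-dimethoxy-4-methylphenyl)-6-methylhepta-1,5-dien-3-olate | C=C(c1cc(OC)c(C)c(OC)c1[Li])[C@H](CC=C(C)C)O[Li] | intermediate
19 | lithium (3S)-2-[2-(dimethoxyboranyl)-3,5-dimethoxy-4-methylphenyl]-6-methylhepta-1,5-dien-3-olate | C=C(c1cc(OC)c(C)c(OC)c1B(OC)OC)[C@H](CC=C(C)C)O[Li] | intermediate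
20 | 6-[(3S)-3-hydroxy-6-methylhepta-1,5-dien-2-yl]-2,4-dimethoxy-3-methylphenol | C=C(c1cc(OC)c(C)c(OC)c1O)[C@H](CC=C(C)C)O | intermediate
21 | (3S)-6-methyl-2-(2,3,5-trimethoxy-4-methylphenyl)hepta-1,5-dien-3-ol | C=C(c1cc(OC)c(C)c(OC)c1OC)[C@H](CC=C(C)C)O | intermediate
22 | angelic acid [(2Z)-2-methylbut-2-enoic acid] | C/C=C(/C)C(=O)O | starting material
23 | (2Z)-2-methylbut-2-enoic 2,4,6-trichlorobenzoic anhydride | C/C=C(/C)C(=O)OC(=O)c1c(Cl)cc(Cl)cc1Cl | intermediate
24 | (3S)-6-methyl-2-(2,3,5-trimethoxy-4-methylphenyl)hepta-1,5-dien-3-yl (2Z)-2-methylbut-2-enoate | C=C(c1cc(OC)c(C)c(OC)c1OC)[C@H](CC=C(C)C)OC(=O)/C(C)=C\C | intermediate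
25 | (3S)-2-(5-methoxy-4-methyl-3,6-dioxocyclohexa-1,4-dien-1-yl)-6-methylhepta-1,5-dien-3-yl (2Z)-2-methylbut-2-enoate | C=C(C1=CC(=O)C(C)=C(OC)C1=O)[C@H](CC=C(C)C)OC(=O)/C(C)=C\C | intermediate
26 | (3S)-2-(2,5-dihydroxy-3-methoxy-4-methylphenyl)-6-methylhepta-1,5-dien-3-yl (2Z)-2-methylbut-2-enoate (CNP0248710.1) | C=C(c1cc(O)c(C)c(OC)c1O)[C@H](CC=C(C)C)OC(=O)/C(C)=C\C | target

Total step count: 12. Longest linear sequence: 10 steps (steps 3 to 7, step 8, steps 9 to 12, from 4-methylpent-3-enoic acid); the arene branch contributes steps 1 and 2.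

Steps most likely to fail

Step 8. The aryne may be consumed by its own lithiated precursor (oligomerisation) faster than by the hindered, alkoxide-bearing alkenyllithium, or the crowded aryllithium may be protonated before it is borylated. The fallback makes C2–O first and C1–C7 by cross-coupling. It sets out from 3: the lithiated chloride 16 is quenched at −78 °C, before lithium chloride is lost, with B(OMe)3 to give dimethyl (6-chloro-2,4-dimethoxy-3-methylphenyl)boronate F1. Oxidation with H2O2 gives 6-chloro-2,4-dimethoxy-3-methylphenol F2, and methylation (Me2SO4, K2CO3) gives 1-chloro-2,3,5-trimethoxy-4-methylbenzene F3. Dianion 15, made from 14 as in step 8, is transmetalated with ZnCl2 to the alkenylzinc chloride F4, and Negishi coupling of F3 with F4 (Pd(OAc)2, SPhos, THF, 60 °C) should give 21, where the route is rejoined.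

Step 7. Hydrogen bromide released when the hydroxyl is borylated may add to the trisubstituted alkene, or bromoboration next to the borinate may be slow and incomplete. The fallback removes the free hydroxyl before the bromoborane is used. It sets out from 12: silylation (TBSCl, imidazole, CH2Cl2) gives tert-butyldimethylsilyl ether F5, bromoboration with 1.2 equiv of B-bromo-9-BBN gives alkenylborane F6, and protonolysis with AcOH gives the silyl ether of the bromo alcohol F7. Cleavage with Bu4NF in THF returns to the route at 14.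

Step 11. The oxidant may attack the aryl-conjugated alkene, or the ortho methoxy pair may be lost in place of the para pair. The fallback oxidises a free para-methoxyphenol, for which the regiochemistry is fixed and a milder oxidant suffices. It sets out from 20: acylation of both hydroxyls with excess mixed anhydride 23 (Et3N, toluene, 80 °C) gives the bis-angelate F8, and pyrrolidine at 0 °C cleaves only the aryl ester to give the phenol mono-angelate F9. Oxidation of F9 with PhI(OAc)2 in MeCN/H2O at 0 °C should give 25, where the route is rejoined before the dithionite reduction.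

Further compounds
F1 | step 8 | dimethyl (6-chloro-2,4-dimethoxy-3-methylphenyl)boronate | COB(OC)c1c(Cl)cc(OC)c(C)c1OC
F2 | step 8 | 6-chloro-2,4-dimethoxy-3-methylphenol | COc1cc(Cl)c(O)c(OC)c1C
F3 | step 8 | 1-chloro-2,3,5-trimethoxy-4-methylbenzene | COc1cc(Cl)c(OC)c(OC)c1C
F4 | step 8 | chlorozinc (3S)-2-(chlorozincio)-6-methylhepta-1,5-dien-3-olate | C=C([Zn]Cl)[C@H](CC=C(C)C)O[Zn]Cl
F5 | step 7 | tert-butyldimethyl{[(3S)-6-methylhept-5-en-1-yn-3-yl]oxy}silane | C#C[C@H](CC=C(C)C)O[Si](C)(C)C(C)(C)C
F6 | step 7 | 9-{(1Z,3S)-2-bromo-3-[(tert-butyldimethylsilyl)oxy]-6-methylhepta-1,5-dien-1-yl}-9-borabicyclo[3.3.1]nonane | Br/C(=C\B1C2CCCC1CCC2)[C@H](CC=C(C)C)O[Si](C)(C)C(C)(C)C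
F7 | step 7 | {[(3S)-2-bromo-6-methylhepta-1,5-dien-3-yl]oxy}(tert-butyl)dimethylsilane | C=C(Br)[C@H](CC=C(C)C)O[Si](C)(C)C(C)(C)C
F8 | step 11 | (3S)-2-{3,5-dimethoxy-4-methyl-2-[(2Z)-2-methylbut-2-enoyloxy]phenyl}-6-methylhepta-1,5-dien-3-yl (2Z)-2-methylbut-2-enoate | C=C(c1cc(OC)c(C)c(OC)c1OC(=O)/C(C)=C\C)[C@H](CC=C(C)C)OC(=O)/C(C)=C\C
F9 | step 11 | (3S)-2-(2-hydroxy-3,5-dimethoxy-4-methylphenyl)-6-methylhepta-1,5-dien-3-yl (2Z)-2-methylbut-2-enoate | C=C(c1cc(OC)c(C)c(OC)c1O)[C@H](CC=C(C)C)OC(=O)/C(C)=C\C
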